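**Retrosynthetic overview**
- The pyridone ring is formed last. It is opened at N1–C8a (C–N coupling) and C4–C4a (acyl ring closure), giving (S)-2-iodo-4-(5-phenylpentyl)cyclohex-2-enone and methyl 3-amino-2-methoxybut-2-enoate.
- The iodoenone comes from (S)-4-(5-phenylpentyl)cyclohex-2-enone by α-iodination; the enamino ester comes from methyl 2-methoxy-3-oxobutanoate and ammonia.
- The carbocycle is formed first, by intramolecular aldol condensation of (S)-5-oxo-2-(5-phenylpentyl)hexanal. That keto aldehyde comes from an organocatalytic Michael addition of 7-phenylheptanal to methyl vinyl ketone, which sets the only stereocentre.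
- 7-Phenylheptanal comes from 7-phenylheptan-1-ol.
- Ring order: cyclohexenone ring, then the 4-pyridone ring.

Assumption: the target's stereocentre (C5 of the tetrahydroquinolinedione) is read from the SMILES as S, and 7-phenylheptan-1-ol, but-3-en-2-one and methyl 2-methoxy-3-oxobutanoate are bought.

**Step 1**
Reactants: 1 7-phenylheptan-1-ol
Product: 2 7-phenylheptanal
Conditions: TEMPO (1 mol%), KBr (10 mol%), NaOCl (1.1 equiv), NaHCO3, CH2Cl2/H2O, 0 °C
Reagents that add atoms: none
Why: Anelli oxidation, in which the oxoammonium ion made from TEMPO and hypochlorite oxidises the primary alcohol and the buffered two-phase medium stops at the aldehyde; no stereocentre is involved.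

**Step 2**
Reactants: 2 7-phenylheptanal; 3 but-3-en-2-one (methyl vinyl ketone)
Product: 5 (S)-4-(5-phenylpentyl)cyclohex-2-en-1-one, via (S)-5-oxo-2-(5-phenylpentyl)hexanal 4 (not isolated)
Conditions: (R)-2-[methoxy(diphenyl)methyl]pyrrolidine (5 mol%), ethyl 3,4-dihydroxybenzoate (20 mol%), 3 (1.5 equiv), neat, 4 °C; excess 3 off in vacuo; then LiOH (0.5 equiv), i-PrOH, rt
Reagents that add atoms: none
Why: Enamine-catalysed Michael addition followed by intramolecular aldol condensation (Robinson-type annulation), in which the anti E-enamine of 2 is shielded on one face by the methoxy(diphenyl)methyl group so that 3 adds to the open face and the (R)-catalyst gives the S aldehyde 4, whose methyl ketone enolate then closes on the aldehyde and dehydrates, leaving the stereocentre as the non-enolised C4 of the enone.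

**Step 3**
Reactants: 5 (S)-4-(5-phenylpentyl)cyclohex-2-en-1-one
Product: 6 (S)-2-iodo-4-(5-phenylpentyl)cyclohex-2-en-1-one
Conditions: I2 (1.5 equiv), K2CO3 (1.2 equiv), DMAP (20 mol%), THF/H2O (1:1), rt
Reagents that add atoms: iodine, II
Why: Baylis–Hillman-type α-iodination of an enone, in which DMAP adds reversibly at C3, the resulting enolate is iodinated at C2 and DMAP is expelled, so C4 is never deprotonated and the stereocentre is kept.

**Step 4**
Reactants: 7 methyl 2-methoxy-3-oxobutanoate
Product: 8 methyl (E)-3-amino-2-methoxybut-2-enoate (amino group cis to the ester)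
Conditions: NH4OAc (5 equiv), MeOH, rt
Reagents that add atoms: ammonium acetate, CC(=O)[O-].[NH4+]
Why: β-Enamino ester formation by condensation of ammonia with the ketone carbonyl of the β-keto ester, the product being held by the N–H···O=C hydrogen bond as the isomer with the amino group cis to the ester.

**Step 5**
Reactants: 6 (S)-2-iodo-4-(5-phenylpentyl)cyclohex-2-en-1-one; 8 methyl (E)-3-amino-2-methoxybut-2-enoate
Product: 10 (S)-3-methoxy-2-methyl-5-(5-phenylpentyl)-5,6,7,8-tetrahydroquinoline-4,8(1H)-dione, via N-alkenyl enamino ester 9 (not isolated)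
Conditions: CuI (10 mol%), N,N'-dimethylethane-1,2-diamine (20 mol%), Cs2CO3 (2.5 equiv), 1,4-dioxane, 60 °C then 100 °C
Reagents that add atoms: none
Why: Proposed new method: a copper-catalysed aza-annulation of a 2-iodoenone with a primary β-enamino ester, in which the amide-like nitrogen of 8 (its carbon terminus is blocked by the 2-methoxy group) is N-alkenylated at the C–I bond of 6 through a monovalent/trivalent copper cycle to form the N1–C8a bond, and the caesium salt of the divinylamine 9, an aza-trienolate, then closes by 6π-electrocyclisation (equivalently an intramolecular Claisen-type acylation of the enamine β-carbon C4a by the ester), loses methoxide and tautomerises to the 4-pyridone without touching the stereocentre; the closest known reactions are the CuI/diamine Goldberg amidation of vinyl iodides, the amidation–Camps sequence and the Conrad–Limpach synthesis of 4-quinolones.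

**Compound list**
1 | 7-phenylheptan-1-ol | OCCCCCCCc1ccccc1 | starting material
2 | 7-phenylheptanal | O=CCCCCCCc1ccccc1 | intermediate
3 | but-3-en-2-one (methyl vinyl ketone) | CC(=O)C=C | starting material
4 | (S)-5-oxo-2-(5-phenylpentyl)hexanal | O=C[C@@H](CCCCCc1ccccc1)CCC(C)=O | intermediate
5 | (S)-4-(5-phenylpentyl)cyclohex-2-en-1-one | O=C1C=C[C@@H](CCCCCc2ccccc2)CC1 | intermediate
6 | (S)-2-iodo-4-(5-phenylpentyl)cyclohex-2-en-1-one | O=C1C(I)=C[C@@H](CCCCCc2ccccc2)CC1 | intermediate
7 | methyl 2-methoxy-3-oxobutanoate | COC(=O)C(OC)C(C)=O | starting material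
8 | methyl (E)-3-amino-2-methoxybut-2-enoate | COC(=O)/C(OC)=C(/C)N | intermediate
9 | methyl (E)-2-methoxy-3-{[(3S)-6-oxo-3-(5-phenylpentyl)cyclohex-1-en-1-yl]amino}but-2-enoate | COC(=O)/C(OC)=C(/C)NC1=C[C@@H](CCCCCc2ccccc2)CCC1=O | intermediate
10 | (S)-3-methoxy-2-methyl-5-(5-phenylpentyl)-5,6,7,8-tetrahydroquinoline-4,8(1H)-dione | COc1c(C)[nH]c2c(c1=O)[C@@H](CCCCCc1ccccc1)CCC2=O | target

**Step count**
Total: 5 steps. Longest linear sequence: 4 steps (1 → 2 → 5 → 6 → 10); step 4 is a one-step side branch.

**Three steps most likely to fail**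

Step 5 (the proposed new aza-annulation). The coupling may lose out to C-Michael addition of 8 to the enone or to loss of iodine, and the ring closure may stall at 9 because the side chain sits next to the reacting carbon. The fallback uses known reactions only; it sets out from 6 and comes back at 9. Goldberg amidation of 6 with tert-butyl carbamate (CuI, N,N'-dimethylethane-1,2-diamine, K3PO4, toluene, 60 °C) gives tert-butyl N-[(3S)-6-oxo-3-(5-phenylpentyl)cyclohex-1-en-1-yl]carbamate F1. Trifluoroacetic acid in CH2Cl2 at 0 °C removes the carbamate to give (S)-2-amino-4-(5-phenylpentyl)cyclohex-2-en-1-one F2, handled as its trifluoroacetate. Condensation of F2 with 7 (AcOH cat., 4 Å sieves, benzene, 40 °C; first stage of a Conrad–Limpach synthesis) gives 9, now isolated. Compound 9 is closed to 10 thermally (Ph2O, 240 °C, 15 min; second stage of the Conrad–Limpach synthesis).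

Step 2 (Michael addition and aldol condensation). The Michael addition may give insufficient ee with this long-chain aldehyde, and base may erode the aldehyde stereocentre before ring closure. The fallback replaces catalysis by an auxiliary; it sets out from 2 and comes back at 4. Condensation of 2 with (S)-1-amino-2-(methoxymethyl)pyrrolidine gives (E)-N-[(2S)-2-(methoxymethyl)pyrrolidin-1-yl]-7-phenylheptan-1-imine F3. Deprotonation with LiN(i-Pr)2 (THF, 0 °C) and alkylation with 2-(2-bromoethyl)-2-methyl-1,3-dioxolane at −100 °C gives (E,2S)-N-[(2S)-2-(methoxymethyl)pyrrolidin-1-yl]-2-[2-(2-methyl-1,3-dioxolan-2-yl)ethyl]-7-phenylheptan-1-imine F4. Ozonolysis (O3, CH2Cl2, −78 °C) cleaves the hydrazone to (S)-2-[2-(2-methyl-1,3-dioxolan-2-yl)ethyl]-7-phenylheptanal F5. Mild acid (pyridinium p-toluenesulfonate, acetone/H2O) removes the ketal to give 4, which is cyclised to 5 as in the second stage of step 2.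

Step 3 (α-iodination). Attack of DMAP at C3 may be slow next to the substituted C4, and the iodoenone is sensitive to light and base. The fallback brings nitrogen in without a halide; it sets out from 5 and comes back at 9. Nucleophilic epoxidation (H2O2, NaOH, MeOH, 0 °C) gives mainly the trans epoxide (1R,5S,6R)-5-(5-phenylpentyl)-7-oxabicyclo[4.1.0]heptan-2-one F6. Opening at the α-carbon with NaN3 (AcOH, EtOH/H2O, 60 °C) and loss of water gives (S)-2-azido-4-(5-phenylpentyl)cyclohex-2-en-1-one F7. Staudinger reaction with PPh3 (THF, rt) gives (S)-4-(5-phenylpentyl)-2-[(triphenylphosphoranylidene)amino]cyclohex-2-en-1-one F8. Aza-Wittig condensation of F8 with the ketone of 7 (toluene, 80 °C) gives 9 after tautomerisation. Compound 9 is closed to 10 with Cs2CO3 in 1,4-dioxane at 100 °C as in step 5, without copper.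

**Further compounds**
F1 | step 5 | tert-butyl N-[(3S)-6-oxo-3-(5-phenylpentyl)cyclohex-1-en-1-yl]carbamate | CC(C)(C)OC(=O)NC1=C[C@@H](CCCCCc2ccccc2)CCC1=O
F2 | step 5 | (S)-2-amino-4-(5-phenylpentyl)cyclohex-2-en-1-one | NC1=C[C@@H](CCCCCc2ccccc2)CCC1=O
F3 | step 2 | (E)-N-[(2S)-2-(methoxymethyl)pyrrolidin-1-yl]-7-phenylheptan-1-imine | COC[C@@H]1CCCN1/N=C/CCCCCCc1ccccc1
F4 | step 2 | (E,2S)-N-[(2S)-2-(methoxymethyl)pyrrolidin-1-yl]-2-[2-(2-methyl-1,3-dioxolan-2-yl)ethyl]-7-phenylheptan-1-imine | COC[C@@H]1CCCN1/N=C/[C@@H](CCCCCc1ccccc1)CCC1(C)OCCO1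
F5 | step 2 | (S)-2-[2-(2-methyl-1,3-dioxolan-2-yl)ethyl]-7-phenylheptanal | O=C[C@@H](CCCCCc1ccccc1)CCC1(C)OCCO1
F6 | step 3 | (1R,5S,6R)-5-(5-phenylpentyl)-7-oxabicyclo[4.1.0]heptan-2-one | O=C1CC[C@H](CCCCCc2ccccc2)[C@H]2O[C@@H]12
F7 | step 3 | (S)-2-azido-4-(5-phenylpentyl)cyclohex-2-en-1-one | [N-]=[N+]=NC1=C[C@@H](CCCCCc2ccccc2)CCC1=O
F8 | step 3 | (S)-4-(5-phenylpentyl)-2-[(triphenylphosphoranylidene)amino]cyclohex-2-en-1-one | O=C1CC[C@H](CCCCCc2ccccc2)C=C1N=P(c1ccccc1)(c1ccccc1)c1ccccc1
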